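The readings come from a simulation for an exercise, noise included.

- The constants of this catalyst are not to hand, so a loss read from the runs stands in for them, and the flask is bracketed from both ends.

| flask | Q | G | remark | time |
|---|---|---|---|---|
| Wednesday's | 20 mM | 2.8 mM | run made earlier |  |
| Monday's | 20 mM | 4.4 mM | run made earlier |  |
| Saturday's | 40 mM | 2 mM | run made earlier |  |
| flask | 20 mM | 2.0 mM |  | 2.5 min |

| run | time / s | E / % | Q / % | X / % | D / % |
|---|---|---|---|---|---|
| Wednesday's | 20.0 | 0.1 | 99.4 | 0 | 0.4 |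
| Wednesday's | 40.0 | 0.4 | 98.9 | 0.8 | 0.9 |
| Wednesday's | 50.0 | 0.5 | 98.1 | 0.3 | 0.9 |
| Wednesday's | 80.0 | 1.0 | 95.7 | 2.3 | 1.5 |
| Wednesday's | 90.0 | 1.7 | 94.2 | 3.8 | 0.8 |
| Monday's | 10.0 | 0.4 | 100.2 | 0.1 | 0.4 |
| Monday's | 25.0 | 0.7 | 99.1 | 0.3 | 1.1 |
| Monday's | 40.0 | 1.0 | 97.2 | 0.4 | 1.6 |
| Monday's | 60.0 | 1.3 | 95.4 | 2.6 | 1.1 |
| Monday's | 90.0 | 1.9 | 91.4 | 5.4 | 2.1 |
| Saturday's | 10.0 | 0.3 | 100.1 | 0.2 | 0 |
| Saturday's | 15.0 | 0.6 | 100.2 | 0 | 0.2 |
| Saturday's | 25.0 | 0.1 | 99.8 | 0.1 | 0 |
| Saturday's | 50.0 | 0.5 | 99.0 | 0.3 | 0.4 |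
| Saturday's | 90.0 | 0.9 | 97.4 | 1.7 | 0.7 |

(readings scatter by 0.3 percentage points)

- the species in which most of what was charged as Q, at 2.5 min sits (X / E / D / Q)
- the largest share itself, whichever of these holds it, in percent of the Q charged



- Taking the loss of Q as proportional to the G charged and to the square of the time, Wednesday's last reading foretells for the flask a lost fraction of 11.5 %. This is the onset loss, the fraction of Q that a run's last reading foretells for the flask under that square law. Monday's last reading gives 10.9 %.
- Lower bound on Q: Monday's loss grows 1.87-fold from 60.0 s to 90.0 s, slower than the 2.25-fold of a square law. So the square law overstates the loss, and by my reckoning the flask keeps at least 88.5 %.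
- Upper bound on Q: the loss still accelerates through this induction period, so Monday's last slope, 0.0182 /mM/min of the charge, held flat after 90.0 s, understates it. That leaves the flask at most 92.2 %.
- The forecast, Q at 88 %, calls the rate “nearly proportional to G” and stands just below this bracket.
- The flask holds Q at 91.1 %, inside the bracket, with X at 6.74 %.

    J ⇌ L (K = 3.10, k = 0.140 /min)
    Q + J ⇌ D (K = 810 /M, k = 250 /M/min)
    D → E (k = 4.40 /min)
    E → J + X (k = 5.00 /min)
    G ⇌ J (K = 0.450, k = 0.240 /min)

- The flask's Q stands this high partly through the sluggishness of the activation from G to J, together with the short run: with that sluggishness removed Q stands at 79.1 %, and ten times as long leaves 13.6 %. The flask lost 0.772 of the onset loss. That same share of the onset loss, scaled to the neighbour charged with 3.4 mM of G, gives 84.9 % of Q, and that neighbour holds 85.1 %.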